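**Assumption:** briarane numbering (C1–C20) is used for every intermediate, and the given SMILES defines the absolute configuration. Nothing here has been run; selectivities are predictions.

## Retrosynthetic overview

1. Target 37 ⇐ ring-A diene 36 by a final face- and site-selective OsO4 cis-dihydroxylation (C11, C12); the C2 and C9 acetates come from ketone reduction and MOM removal.
2. The γ-lactone (C8–C17 bond, C8 and C17 stereocentres) and the C6 chloride come last, from the 6,7-diol 30: acyloxonium opening by chloride, then intramolecular Reformatsky closure.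
3. Key step: the 6/10 briarane core 29 ⇐ transannular disrotatory 6π-electrocyclisation of the 14-membered cembranoid (1Z,12Z,10E)-triene 28, forming C1–C10 (cembrane C8–C3) and ring A plus the ten-membered ring in one event.
4. The 14-membered ring 28 ⇐ acyclic bis(vinyl iodide) 26 by double Stille "stitching" with (Z)-1,2-bis(trimethylstannyl)ethene (C12, C13).
5. 26 ⇐ D-tartrate (C5–C8), an alkoxyallenylzinc (C9–C11, C20), a silylacetylide (C3, C4), a Wittig CH2 (C16) and (Z)-3-iodo-2-methylacrolein (C1, C2, C14, C15). Ring order: 14-membered carbocycle → ring A + ten-membered ring → lactone.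

## Route

Step 1
Reactants: 1 prop-2-yn-1-ol
Product: 3 (Z)-3-iodo-2-methylprop-2-en-1-ol (iodine cis to CH2OH), via chelated vinylmagnesium alkoxide 2 (not isolated)
Conditions: MeMgBr (2.2 equiv), CuI (10 mol %), THF, −10 °C → rt; then I2, −40 °C; H2O
Reagents that add atoms: methylmagnesium bromide, C[Mg]Br; iodine, II
Why: CuI-catalysed anti-carbomagnesiation of the propargylic alkoxide (Duboudin–Normant type) puts magnesium cis to the CH2O arm through a five-membered chelate, and iodinolysis with retention gives the (Z)-iodide that later places C2 "inside" the triene.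

Step 2
Reactants: 3 (Z)-3-iodo-2-methylprop-2-en-1-ol
Product: 4 (Z)-3-iodo-2-methylprop-2-enal
Conditions: MnO2, CH2Cl2, rt, dark; used at once
Reagents that add atoms: none
Why: MnO2 allylic oxidation is neutral and keeps the (Z)-geometry of the β-iodo enal.

Step 3
Reactants: 5 but-2-yn-1-ol
Product: 6 1-(methoxymethoxy)but-2-yne
Conditions: MeOCH2Cl, i-Pr2NEt, CH2Cl2, 0 °C → rt
Reagents that add atoms: chloromethyl methyl ether, COCCl
Why: Standard MOM protection (O-alkylation) gives the ether whose O–CH2 position can be metalated.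

Step 4
Reactants: 7 acetylene; 8 hexamethylditin
Product: 9 (Z)-1,2-bis(trimethylstannyl)ethene
Conditions: Pd(PPh3)4 (2 mol %), dioxane, 60 °C, sealed tube
Reagents that add atoms: none
Why: Palladium-catalysed distannylation of an alkyne is a syn addition of Sn–Sn, so only the (Z)-isomer forms.

Step 5
Reactants: 10 triethyl orthopropionate
Product: 11 2-bromo-1,1,1-triethoxypropane (racemic)
Conditions: Br2, pyridine, 0 °C → rt
Reagents that add atoms: bromine, BrBr
Why: α-Bromination of an orthoester through its ketene acetal (McElvain type) gives the orthoester of 2-bromopropanoic acid needed in step 17.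

Step 6
Reactants: 12 dimethyl (4S,5S)-2,2-dimethyl-1,3-dioxolane-4,5-dicarboxylate (D-tartrate acetonide)
Product: 13 (4S,5S)-N4,N5-dimethoxy-N4,N5,2,2-tetramethyl-1,3-dioxolane-4,5-dicarboxamide
Conditions: MeNH(OMe)·HCl, i-PrMgCl, THF, −20 °C
Reagents that add atoms: N,O-dimethylhydroxylamine hydrochloride, CNOC.Cl
Why: Weinreb amidation of both esters with the magnesium amide leaves the trans-acetonide stereocentres (future C6 and C7) untouched.

Step 7
Reactants: 13 bis-Weinreb amide
Product: 14 (4S,5S)-5-formyl-N-methoxy-N,2,2-trimethyl-1,3-dioxolane-4-carboxamide (C8 aldehyde, C5 amide)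
Conditions: i-Bu2AlH (1.0 equiv), THF, −78 °C; aq. potassium sodium tartrate; used crude, 13 recycled
Reagents that add atoms: none
Why: Partial reduction of one Weinreb amide through its stable chelated hemiaminal desymmetrises the C2-symmetric diamide, and either amide gives the same aldehyde.

Step 8
Reactants: 14 aldehyde amide; 6 1-(methoxymethoxy)but-2-yne
Product: 17 alkynol (C5 Weinreb amide; 6,7-O-isopropylidene; 8-OH; 9-OMOM; C10≡C11–CH3; 7,8-anti and 8,9-anti; 9R), via lithiated propargyl ether 15 (not isolated), via allenylzinc bromide 16 (not isolated)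
Conditions: 6, s-BuLi, THF, −78 °C; ZnBr2; then 14, −78 → −20 °C; H2O
Reagents that add atoms: none
Why: SE2′ addition of a γ-alkoxyallenylzinc (Marshall/Normant-type propargylation) is anti-selective, and Felkin–Anh attack anti to the C7–O bond makes 7,8 anti, so C9 ends up 7,9-syn as in the target (C8 is oxidised later).

Step 9
Reactants: 17 alkynol
Product: 19 (E)-vinyl iodide (C10H=C11(CH3)I with C9 trans to iodine), via (E)-vinylstannane 18 (not isolated)
Conditions: Bu3SnH, PdCl2(PPh3)2 (3 mol %), THF, 0 °C; then I2, CH2Cl2, 0 °C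
Reagents that add atoms: iodine, II
Why: Palladium-catalysed syn-hydrostannation puts tin on the less hindered methyl-bearing alkyne carbon, and iododestannylation with retention gives the (E)-trisubstituted iodide.

Step 10
Reactants: 19 vinyl iodide Weinreb amide
Product: 20 C5 ynone (Me3Si–C4≡C3–C5(=O)–)
Conditions: LiC≡CSiMe3 (2.5 equiv), THF, −78 → −20 °C; H2O
Reagents that add atoms: lithium (trimethylsilyl)acetylide, [Li]C#C[Si](C)(C)C
Why: Acetylide addition to a Weinreb amide stops at the ketone through the chelated tetrahedral intermediate, and the vinyl iodide is inert to the acetylide.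

Step 11
Reactants: 20 ynone
Product: 22 terminal enyne (HC3≡C4–C5(=CH2)–), via silyl enyne 21 (not isolated)
Conditions: Ph3PCH3Br, KN(SiMe3)2, THF, −78 → 0 °C; then K2CO3, MeOH, rt
Reagents that add atoms: methyltriphenylphosphonium bromide, C[P+](c1ccccc1)(c1ccccc1)c1ccccc1.[Br-]
Why: Wittig methylenation installs C16, and carbonate methanolysis removes the alkynyl silane; the trans-acetonide is the thermodynamic epimer, so C6 is not at risk.

Step 12
Reactants: 22 terminal enyne; 4 (Z)-3-iodo-2-methylprop-2-enal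
Product: 24 propargylic diol (C2–OH as an epimer mixture; both vinyl iodides in place), via bromomagnesium acetylide alkoxide 23 (not isolated)
Conditions: EtMgBr (2.1 equiv), THF, 0 °C; then 4, −40 → 0 °C; H2O
Reagents that add atoms: none
Why: 1,2-Addition of an alkynyl Grignard to the enal forms C2–C3, and the C2 configuration is irrelevant because it is oxidised in step 14.

Step 13
Reactants: 24 propargylic diol
Product: 25 (3Z)-diene diol (C3=C4 cis; C5=C16 intact)
Conditions: Zn dust activated with Cu(OAc)2 and AgNO3, MeOH/H2O (1:1), 40 °C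
Reagents that add atoms: none
Why: Boland-type zinc semireduction is specific for conjugated enynes and gives the (Z)-alkene by syn delivery of hydrogen, without the Pd/H2 that would endanger the C–I bonds.

Step 14
Reactants: 25 (3Z)-diene diol
Product: 26 seco-diketone bis(vinyl iodide) (C2 and C8 ketones)
Conditions: Dess–Martin periodinane (3 equiv), NaHCO3, CH2Cl2, 0 °C; used directly
Reagents that add atoms: none
Why: Dess–Martin oxidation converts both secondary alcohols under buffered conditions, and removing H-2 is what later shuts off the [1,7]-hydrogen shift of the triene.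

Step 15
Reactants: 26 seco-diketone bis(vinyl iodide); 9 (Z)-1,2-bis(trimethylstannyl)ethene
Product: 29 briarane diketone acetonide (ring A 11,13-diene; C1 and C10 as in 37; 6,7-acetonide; 9-OMOM), via dienylstannane 27 (not isolated), via macrocyclic triene 28 (not isolated)
Conditions: 9 (1.05 equiv), Pd2(dba)3 (10 mol %), AsPh3 (40 mol %), THF, 1 mM, syringe pump, 45 °C; then 90 °C, sealed
Reagents that add atoms: none
Why: Proposed new method: a double Stille "stitching" (closest precedent: stitching macrocyclisations of bis(vinyl iodides) with 1,2-distannylethenes) closes the 14-membered (1Z,12Z,10E)-triene 28, which then undergoes thermal disrotatory 6π-electrocyclisation (closest precedent: (Z)-hexatriene to cyclohexadiene closures) across the ring to form C1–C10; Me-15 and C9 are both "outside" and so end up cis (the trans ring fusion of the target), the C2 ketone has no hydrogen for a competing [1,7]-shift, and A(1,3) strain holds H-9 in the plane of C10=C11 so that C1 should bond to the face of C10 carrying the C8 tether, giving the target C1/C10 configuration.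

Step 16
Reactants: 29 briarane diketone acetonide
Product: 30 6,7-diol (6-OH epimeric to the future chloride; 7-OH as in 37)
Conditions: AcOH/H2O (4:1), 45 °C
Reagents that add atoms: none
Why: Acid-catalysed acetonide hydrolysis is mild enough to leave the MOM ether and the ring-A diene intact.

Step 17
Reactants: 30 6,7-diol; 11 2-bromo-1,1,1-triethoxypropane
Product: 32 (6S)-chloride 7-(2-bromopropanoate), via cyclic orthoester 31 (not isolated)
Conditions: 11, pyridinium p-toluenesulfonate (cat.), CH2Cl2, rt; concentrate; Me3SiCl, CH2Cl2, 0 °C → rt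
Reagents that add atoms: chlorotrimethylsilane, C[Si](C)(C)Cl
Why: In this Sharpless–Kolb acyloxonium sequence Me3SiCl ionises the cyclic orthoester to a 1,3-dioxolan-2-ylium ion, and chloride opens it by SN2 at the allylic C6 (the carbon remote from the C8 carbonyl) with inversion, setting the C6 chloride and leaving the bromoacyl group on O7.

Step 18
Reactants: 32 chloro bromoester
Product: 33 γ-lactone (8-OH, 17-CH3, C7 and C6 as in 37; C2 ketone; 9-OMOM)
Conditions: Zn dust (Me3SiCl-activated), THF, 0 °C → rt; H2O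
Reagents that add atoms: none
Why: The intramolecular Reformatsky reaction adds the zinc enolate to the C8 ketone in a 5-exo closure whose transition state keeps C6/C9 and C9/CH3-18 trans on the forming ring, which gives 8-OH cis to C6 and to the 17-methyl as required.

Step 19
Reactants: 33 lactone MOM ether
Product: 34 9-alcohol
Conditions: Me3SiOTf, 2,2'-bipyridyl, CH2Cl2, 0 °C; then H2O
Reagents that add atoms: none
Why: MOM cleavage through a bipyridinium acetal salt (Fujioka type) is buffered and thiol-free, so the dienone, the allylic chloride and the β-hydroxy lactone survive.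

Step 20
Reactants: 34 9-alcohol (C2 ketone)
Product: 35 (2R)-2,9-diol
Conditions: (S)-2-methyl-CBS-oxazaborolidine [(S)-1-methyl-3,3-diphenyltetrahydro-1H,3H-pyrrolo[1,2-c][1,3,2]oxazaborole] (0.5 equiv), catecholborane, toluene/CH2Cl2, −78 °C
Reagents that add atoms: none
Why: Corey–Bakshi–Shibata 1,2-reduction of the dienone with catecholborane (which does not hydroborate the diene at −78 °C) should deliver hydride under reagent control, taking the fully substituted C1 flank as the large group, to give the 2R alcohol.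

Step 21
Reactants: 35 2,9-diol
Product: 36 2,9-diacetate
Conditions: Ac2O, 4-(dimethylamino)pyridine, pyridine, CH2Cl2, 0 °C → rt
Reagents that add atoms: acetic anhydride, CC(=O)OC(C)=O
Why: Acylation takes the two secondary alcohols and leaves the tertiary 8-OH untouched.

Step 22
Reactants: 36 2,9-diacetate
Product: 37 target CNP0317097.1
Conditions: OsO4 (1.05 equiv), pyridine, THF, −78 → −40 °C; aq. NaHSO3
Reagents that add atoms: osmium tetroxide, O=[Os](=O)(=O)=O
Why: Stoichiometric OsO4 cis-dihydroxylation should pick the most electron-rich alkene (trisubstituted C11=C12 of the ring-A diene; the other diene is deactivated by allylic OAc and Cl) and attack anti to the C9 substituent on C10 and to the axial CH3-15, giving the 11,12-cis-diol on the face of H-10.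

## Compound list

1 | prop-2-yn-1-ol | C#CCO | starting material
2 | chelated (Z)-vinylmagnesium alkoxide from 1 (not isolated) | Br[Mg]/C=C(/C)CO[Mg]Br | intermediate
3 | (Z)-3-iodo-2-methylprop-2-en-1-ol | I/C=C(/C)CO | intermediate
4 | (Z)-3-iodo-2-methylprop-2-enal | I/C=C(/C)C=O | intermediate
5 | but-2-yn-1-ol | CC#CCO | starting material
6 | 1-(methoxymethoxy)but-2-yne | CC#CCOCOC | intermediate
7 | acetylene | C#C | starting material
8 | hexamethylditin | C[Sn](C)(C)[Sn](C)(C)C | starting material
9 | (Z)-1,2-bis(trimethylstannyl)ethene | C[Sn](C)(C)/C=C\[Sn](C)(C)C | intermediate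
10 | triethyl orthopropionate (1,1,1-triethoxypropane) | CCC(OCC)(OCC)OCC | starting material
11 | 2-bromo-1,1,1-triethoxypropane (racemic) | CC(Br)C(OCC)(OCC)OCC | intermediate
12 | dimethyl (4S,5S)-2,2-dimethyl-1,3-dioxolane-4,5-dicarboxylate | COC(=O)[C@H]1OC(C)(C)O[C@@H]1C(=O)OC | starting material
13 | (4S,5S)-N4,N5-dimethoxy-N4,N5,2,2-tetramethyl-1,3-dioxolane-4,5-dicarboxamide | CON(C)C(=O)[C@H]1OC(C)(C)O[C@@H]1C(=O)N(C)OC | intermediate
14 | (4S,5S)-5-formyl-N-methoxy-N,2,2-trimethyl-1,3-dioxolane-4-carboxamide | CON(C)C(=O)[C@H]1OC(C)(C)O[C@@H]1C=O | intermediate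
15 | 1-lithio-1-(methoxymethoxy)but-2-yne (not isolated) | CC#CC([Li])OCOC | intermediate
16 | [3-(methoxymethoxy)-1-methylallenyl]zinc bromide (not isolated) | CC([Zn]Br)=C=COCOC | intermediate
17 | alkynol: C5 Weinreb amide, 6,7-acetonide, 8-OH, 9-OMOM, C10≡C11–CH3; 7,8-anti, 8,9-anti, 9R | CON(C)C(=O)[C@H]1OC(C)(C)O[C@@H]1[C@H](O)[C@H](OCOC)C#CC | intermediate
18 | (E)-C11 tributylvinylstannane of 17 (not isolated) | CON(C)C(=O)[C@H]1OC(C)(C)O[C@@H]1[C@H](O)[C@H](OCOC)/C=C(\C)[Sn](CCCC)(CCCC)CCCC | intermediate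
19 | (E)-C11 vinyl iodide, C5 Weinreb amide | CON(C)C(=O)[C@H]1OC(C)(C)O[C@@H]1[C@H](O)[C@H](OCOC)/C=C(\C)I | intermediate
20 | C5 (trimethylsilyl)ynone | C[Si](C)(C)C#CC(=O)[C@H]1OC(C)(C)O[C@@H]1[C@H](O)[C@H](OCOC)/C=C(\C)I | intermediate
21 | silyl enyne, C5=C16 methylene (not isolated) | C[Si](C)(C)C#CC(=C)[C@H]1OC(C)(C)O[C@@H]1[C@H](O)[C@H](OCOC)/C=C(\C)I | intermediate
22 | terminal enyne C3–C11 fragment | C#CC(=C)[C@H]1OC(C)(C)O[C@@H]1[C@H](O)[C@H](OCOC)/C=C(\C)I | intermediate
23 | bromomagnesium acetylide alkoxide of 22 (not isolated) | Br[Mg]C#CC(=C)[C@H]1OC(C)(C)O[C@@H]1[C@H](O[Mg]Br)[C@H](OCOC)/C=C(\C)I | intermediate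
24 | propargylic diol, full C1–C11/C14 chain, C2 epimers, bis(vinyl iodide) | I/C=C(/C)C(O)C#CC(=C)[C@H]1OC(C)(C)O[C@@H]1[C@H](O)[C@H](OCOC)/C=C(\C)I | intermediate
25 | (3Z)-diene diol | I/C=C(/C)C(O)/C=C\C(=C)[C@H]1OC(C)(C)O[C@@H]1[C@H](O)[C@H](OCOC)/C=C(\C)I | intermediate
26 | seco-diketone bis(vinyl iodide): (14Z)-C14 iodide, C2 and C8 ketones, (3Z), (10E)-C11 iodide | I/C=C(/C)C(=O)/C=C\C(=C)[C@H]1OC(C)(C)O[C@@H]1C(=O)[C@H](OCOC)/C=C(\C)I | intermediate
27 | (12Z)-C12 trimethylstannyl diene from the first Stille coupling (not isolated) | C[Sn](C)(C)/C=C\C=C(\C)C(=O)/C=C\C(=C)[C@H]1OC(C)(C)O[C@@H]1C(=O)[C@H](OCOC)/C=C(\C)I | intermediate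
28 | 14-membered cembranoid (1Z,12Z,10E,3Z)-tetraene diketone (not isolated) | C/C1=C/C=C\C(C)=C\[C@@H](OCOC)C(=O)[C@H]2OC(C)(C)O[C@@H]2C(=C)/C=C\C1=O | intermediate
29 | briarane diketone acetonide: ring-A 11,13-diene, C1/C9/C10 as in 37, C2 and C8 ketones, 6,7-acetonide, 9-OMOM | C=C1/C=C\C(=O)[C@@]2(C)C=CC=C(C)[C@@H]2[C@@H](OCOC)C(=O)[C@H]3OC(C)(C)O[C@H]13 | intermediate
30 | 6,7-diol of 29 | C=C1/C=C\C(=O)[C@@]2(C)C=CC=C(C)[C@@H]2[C@@H](OCOC)C(=O)[C@@H](O)[C@@H]1O | intermediate
31 | 6,7-cyclic orthoester, 2-(1-bromoethyl)-2-ethoxy-1,3-dioxolane (not isolated) | C=C1/C=C\C(=O)[C@@]2(C)C=CC=C(C)[C@@H]2[C@@H](OCOC)C(=O)[C@H]3OC(OCC)(C(C)Br)O[C@H]13 | intermediate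
32 | (6S)-6-chloro 7-O-(2-bromopropanoyl) diketone | C=C1/C=C\C(=O)[C@@]2(C)C=CC=C(C)[C@@H]2[C@@H](OCOC)C(=O)[C@@H](OC(=O)C(C)Br)[C@H]1Cl | intermediate
33 | γ-lactone: 8-OH, 17-CH3, C2 ketone, 9-OMOM, 6-Cl | C=C1/C=C\C(=O)[C@@]2(C)C=CC=C(C)[C@@H]2[C@@H](OCOC)[C@]2(O)[C@@H](C)C(=O)O[C@H]2[C@H]1Cl | intermediate
34 | 9-alcohol, C2 ketone | C=C1/C=C\C(=O)[C@@]2(C)C=CC=C(C)[C@@H]2[C@@H](O)[C@]2(O)[C@@H](C)C(=O)O[C@H]2[C@H]1Cl | intermediate
35 | (2R)-2,9-diol | C=C1/C=C\[C@@H](O)[C@@]2(C)C=CC=C(C)[C@@H]2[C@@H](O)[C@]2(O)[C@@H](C)C(=O)O[C@H]2[C@H]1Cl | intermediate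
36 | 2,9-diacetate, ring-A 11,13-diene | C=C1/C=C\[C@@H](OC(C)=O)[C@@]2(C)C=CC=C(C)[C@@H]2[C@@H](OC(C)=O)[C@]2(O)[C@@H](C)C(=O)O[C@H]2[C@H]1Cl | intermediate
37 | CNP0317097.1 | C=C1/C=C\[C@@H](OC(C)=O)[C@@]2(C)C=C[C@@H](O)[C@@](C)(O)[C@@H]2[C@@H](OC(C)=O)[C@]2(O)[C@@H](C)C(=O)O[C@H]2[C@H]1Cl | target

## Step count and risks

Total step count: 22. Longest linear sequence: 17 steps (steps 6–22, from 12).

The three steps most likely to fail:

**Step 15 (stitching macrocyclisation and transannular electrocyclisation).** The β-iodo dienone termini of 26 may not tolerate palladium, the double coupling may oligomerise, and the facial sense of the ring closure rests on a conformational argument only. The fallback sets out from diol 25, which is more flexible and has no enone. It is stitched with 9 at 25 °C (Pd2(dba)3, AsPh3, THF, high dilution) to the macrocyclic triene diol F1. F1 is kept cold, because its H-2 can undergo a [1,7]-shift, and is oxidised at once with Dess–Martin periodinane to the macrocyclic diketone 28. Heating 28 in toluene at 90 °C returns the route to 29.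

**Step 17 (chloride and bromoester from the diol).** The bromo-substituted acyloxonium ion may form sluggishly, and chloride may attack SN2′ at C16 or at C7. The fallback sets out from 30. SOCl2 and Et3N give the 6,7-cyclic sulfite F2, which is opened at the allylic C6 with LiCl in DMF (inversion) and hydrolysed to the 6-chloro-7-ol F3. Acylation of F3 with 2-bromopropanoyl bromide and pyridine returns the route to 32.

**Step 22 (final dihydroxylation).** OsO4 may also attack the C5=C16/C3=C4 diene of 36. The fallback sets out from 34, where the C2 ketone deactivates that diene by conjugation. OsO4 there gives the 11,12-diol F4, which is protected as the kinetically favoured cis-fused 11,12-acetonide F5 (2,2-dimethoxypropane, pyridinium p-toluenesulfonate). CBS reduction as in step 20 gives the 2-alcohol F6, acetylation gives the 2,9-diacetate F7, and aqueous acetic acid removes the acetonide to return to 37.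

## Further compounds

F1 | step 15 | 14-membered (1Z,12Z,10E,3Z)-tetraene 2,8-diol, 6,7-acetonide, 9-OMOM | C/C1=C/C=C\C(C)=C\[C@@H](OCOC)[C@@H](O)[C@H]2OC(C)(C)O[C@@H]2C(=C)/C=C\C1O
F2 | step 17 | 6,7-cyclic sulfite of 30 | C=C1/C=C\C(=O)[C@@]2(C)C=CC=C(C)[C@@H]2[C@@H](OCOC)C(=O)[C@H]3OS(=O)O[C@H]13
F3 | step 17 | (6S)-6-chloro-7-ol diketone | C=C1/C=C\C(=O)[C@@]2(C)C=CC=C(C)[C@@H]2[C@@H](OCOC)C(=O)[C@@H](O)[C@H]1Cl
F4 | step 22 | 11,12-cis-diol of 34 (C2 ketone, 9-OH) | C=C1/C=C\C(=O)[C@@]2(C)C=C[C@@H](O)[C@@](C)(O)[C@@H]2[C@@H](O)[C@]2(O)[C@@H](C)C(=O)O[C@H]2[C@H]1Cl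
F5 | step 22 | 11,12-acetonide of F4 | C=C1/C=C\C(=O)[C@@]2(C)C=C[C@H]3OC(C)(C)O[C@@]3(C)[C@@H]2[C@@H](O)[C@]2(O)[C@@H](C)C(=O)O[C@H]2[C@H]1Cl
F6 | step 22 | (2R)-2,9-diol 11,12-acetonide | C=C1/C=C\[C@@H](O)[C@@]2(C)C=C[C@H]3OC(C)(C)O[C@@]3(C)[C@@H]2[C@@H](O)[C@]2(O)[C@@H](C)C(=O)O[C@H]2[C@H]1Cl
F7 | step 22 | 2,9-diacetate 11,12-acetonide | C=C1/C=C\[C@@H](OC(C)=O)[C@@]2(C)C=C[C@H]3OC(C)(C)O[C@@]3(C)[C@@H]2[C@@H](OC(C)=O)[C@]2(O)[C@@H](C)C(=O)O[C@H]2[C@H]1Cl
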